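## Structural features

Numbering used throughout: ring C1 (ketone), C2=C3, C4 (acetoxy carbon), C5H2 and spiro C6; lactone C7H2, C8 (carbonyl), ring oxygen and C1'; side chain C2'–C7' (TBS = tert-butyldimethylsilyl, PMB = 4-methoxybenzyl). The core is a cyclohex-2-enone that shares its fully substituted C6 with a γ-butyrolactone (C6, C7, C8, O, C1'), a 2-oxaspiro[4.5]decene, and C1' carries an (E,E)-6-hydroxy-2,6-dimethylhepta-1,4-dienyl chain, a skipped diene that ends in a tertiary allylic alcohol. There are three stereocentres: quaternary C6 (R) and the adjacent lactone carbinol C1' (R), and the remote allylic C4 (S), whose oxygen lies on the same ring face as C1'. The fragile groups are the γ-acetoxy enone (base, and ionisation of the allylic acetate), the C1'–O bond (both a lactone and an allylic ester, so ionisable by acid or zerovalent palladium), the 1,4-diene (can move into conjugation) and the tertiary allylic alcohol (acid). The real difficulty is the quaternary spiro carbon next to an oxygenated stereocentre, with C4 to be controlled from that pair. The key step uses the fact that the C1 carbonyl, C6 and the C1' oxygen form an aldol-type β-hydroxy ketone. If C5–C6 is the bond made by a 1,2-shift, this array maps onto a 2,3-epoxy alcohol whose carbinol carbon (future C1) sits in a cyclopentene, so one stereospecific ring enlargement gives the six-membered ring, C6 and C1' together.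

## Logic of the disconnections

**C4'–C5' (27 ⇒ 24 + 26; 26 ⇒ 25).** Cutting the allyl–alkenyl bond removes the acid-sensitive tertiary allylic alcohol and the skipped diene in one stroke and leaves both to the last step. The gain is that 26 is a five-carbon piece available in one step from 25. The forward coupling must be neutral, must join at the primary allylic terminus of 24, must keep both alkene geometries and must not ionise the allylic lactone or the C4 acetate.

**C2'=C3' and the C4' oxidation level (24 ⇒ 23 ⇒ 22 ⇒ 21 ⇒ 20 ⇒ 19).** The E-trisubstituted alkene is cut by an olefination of the C2' aldehyde in 21, because a stabilised ylide gives this geometry reliably. Behind 21 stand 20 and its ether 19, so the core carries only a protected hydroxymethyl group at C1'. The demands are that 21 does not epimerise at C1' and that the aldehyde of 22 is reduced without touching the C1 ketone.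

**Lactone acyl C8–O bond (19 ⇒ 18 ⇒ 17 ⇒ 16).** Opening the C8–O bond of 19 leads through 18 to 17, with a primary alcohol at C8 and a free C1' hydroxyl, and 17 is 16 without its silyl group. This pair of hydroxyls is what the ring-expansion product offers, so no extra carbon–carbon chemistry is needed. The forward oxidation must prefer the primary alcohol and must find no other oxidisable hydroxyl, so C4 is acetylated first.

**C4–O and C2=C3 (16 ⇒ 15 ⇒ 14 ⇒ 13).** Removing the acetyl group of 16 gives 15, whose 4-oxygenated enone is the retron of the β,γ-epoxy ketone 14, and 14 comes from the isolated C3=C4 alkene of 13. The C1' hydroxyl, still free in 13, can place the oxygen on its own ring face. The demands are syn delivery from a hydroxyl two carbons away from the alkene and an epoxide opening mild enough for a β-hydroxy ketone.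

**C5–C6, the key cut (13 ⇒ 12).** Reversing a 1,2-shift of C5 from C1 to C6 turns 13 into 12. Quaternary C6 and C1' become the two carbons of one epoxide, so their relative and absolute configuration reduce to one alkene geometry and one enantioselective oxidation. The forward step must open the epoxide at C6 only and migrate carbon, not hydride.

**Epoxide C–O bonds (12 ⇒ 11).** Removing the epoxide oxygen leaves achiral 11. The forward epoxidation must select one enantioface and must prefer the allylic trisubstituted alkene over the homoallylic ring alkene.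

**Cyclopentene C=C and the PMB–O bond (11 ⇒ 10 ⇒ 9).** The ring alkene of 11 is cut by metathesis into the two allyl groups of 10, and the ether of 10 is cut to 9. The demands are mono-alkylation at the primary hydroxyl and a catalyst that ignores the trisubstituted alkene.

**Two C–C bonds at the carbinol carbon (9 ⇒ 8 ⇒ 6 + 7).** Both allyl groups are removed in turn, through 8, which leads to 6 and two equivalents of 7. The ring of 6 fixes the Z geometry that later becomes the cis epoxide. The forward step needs 1,2-addition twice and a non-acidic work-up.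

**Butenolide C=C, ester and silyl ether (6 ⇒ 5 ⇒ 4 ⇒ 3 ⇒ 1 + 2).** Metathesis disconnection of the ring alkene of 6 gives 5, and cutting its silyl ether and ester bonds leads through 4 and 3 to 1 and 2. The demand is that 4 is silylated before it can close back to 1.

## Other disconnections considered

Alternative 1: The cut removes both carbonyl carbons: C1–C2 and C1–C6 of the cyclohexenone, and C7–C8 and C8–O of the lactone. It leads to the acyclic Z-iodoalkene A2, which already holds C4, C1' and the whole side chain. In the forward step zerovalent palladium would insert into the C2–I bond, CO would give an acyl complex, and this would add 6-exo to the C6=C7 methylidene. The resulting alkylpalladium has no β-hydrogen, so it would take up a second CO and be captured by the C1' hydroxyl to give A1. Desilylation and acetylation would then finish at 27.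
- In its favour: two rings and four bonds in one operation, both carbonyls from CO, and full convergence. After its key step it would be far shorter than the chosen plan, which needs ten more steps. On this point it is the better plan.
- Against it: C6 would be set under substrate control through a flexible transition state, whereas the chosen plan fixes C6 and C1' by one stereospecific shift. The doubly allylic C1' alcohol and the skipped diene would have to survive palladium and CO. Direct 5-exo carbopalladation and early alkoxycarbonylation are competing channels. A2 itself needs two separately controlled stereocentres and a Z-iodoalkene, so part of the saving is spent before the key step.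
- Comparison: both plans rest on known reaction classes; the cascade simply has more branch points, while the chosen plan pays for its stereochemical security with a longer endgame.

Alternative 2: The cut is the ring oxygen between C8 and C1', so lactone A3 is traced to spirocyclobutanone A4. In the forward step the peracid would add to the C8 carbonyl and the more substituted C1' would migrate with retention, enlarging the four-membered ring to the γ-lactone.
- In its favour: regiochemistry and retention in Baeyer–Villiger oxidation of 2-substituted cyclobutanones are highly predictable, and ring strain makes the oxidation mild. As a single step it is at least the equal of the semipinacol shift, and it avoids an acid-sensitive epoxy alcohol. A3 carries the same PMB-oxymethyl handle at C1', so the side-chain endgame is equal.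
- Against it: A3 is saturated, with C1 at the alcohol level and C4 as a ketal. The enone, the C4 stereocentre and the acetate would all still have to be made, including a reduction of a remote ketone with little bias from C6 and a dehydrogenation. The absolute configuration of C6 and C1' would have to be brought in when the four-membered ring of A4 is built, by an asymmetric cycloaddition or a resolution.
- Comparison: the chosen plan should be shorter overall and has a directing group for C4.

Alternative 3: The cut is C1–C6 and C4–C5, giving diene A6 and dienophile A7. In the forward step a chiral oxazaborolidinium catalyst would activate the formyl group of A7, and endo addition to A6 would give A5.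
- In its favour: the C4 acetate, the C2=C3 alkene, quaternary C6 and an oxygen at C1 arrive in one catalytic enantioselective step from achiral partners. For the carbocycle this is shorter than the chosen plan, which needs four steps after the shift to dress the ring, and it is the better plan on that point.
- Against it: C1' is not set. It would come from adding an alkenyl nucleophile to the neopentyl aldehyde of A5 beside the quaternary centre, in the presence of an ester and an allylic acetate, with no firm basis for facial control. A7 has a doubly activated CH2 and may isomerise into conjugation or polymerise. 2-Substituted acroleins often prefer the exo-formyl mode, so the all-cis outcome is uncertain. A6 is labile.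
- Comparison: the chosen plan is longer but forms C6 and C1' in one stereospecific event.

Key step: step 7

Assumption (chemistry): the (1R,2R) antipode of the bishydroxamic acid ligand in step 6 is taken as the one that delivers oxygen to the required face of 11; if the sense is opposite, the (1S,2S) antipode is used and nothing else changes.

Design remarks: 1 is converted into 5 in one flask so that the hydroxy ester is never isolated. The β,γ-epoxy ketone 14 and the epimerisable aldehyde 21 are consumed where they form. Acetylation precedes desilylation, so the only primary hydroxyl exposed to the oxidant is the one that becomes the lactone carbonyl.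

## Route

Step 1
Reactants: 1 α-methylene-γ-butyrolactone (3-methylideneoxolan-2-one); 2 allyl bromide
Product: 5 prop-2-en-1-yl 4-{[tert-butyl(dimethyl)silyl]oxy}-2-methylidenebutanoate, via potassium 4-hydroxy-2-methylidenebutanoate 3 (not isolated), via allyl 4-hydroxy-2-methylidenebutanoate 4 (not isolated)
Conditions: KOH (1.0 equiv), H2O/THF, 0 °C → rt; evaporate, toluene azeotrope; allyl bromide (1.1 equiv), DMF, rt; then imidazole, TBSCl, rt
Reagents that add atoms: potassium hydroxide, [K+].[OH-]; tert-butyl(chloro)dimethylsilane (TBSCl), CC(C)(C)[Si](C)(C)Cl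
Why: Saponification opens the lactone, the carboxylate is O-alkylated by allyl bromide (SN2) and the freed primary alcohol is silylated in the same pot before it can relactonise; no stereocentre is involved.

Step 2
Reactants: 5 prop-2-en-1-yl 4-{[tert-butyl(dimethyl)silyl]oxy}-2-methylidenebutanoate
Product: 6 3-(2-{[tert-butyl(dimethyl)silyl]oxy}ethyl)furan-2(5H)-one
Conditions: RuCl2(=CHPh)(PCy3)(H2IMes) (second-generation Grubbs catalyst, 3 mol%), CH2Cl2 (0.01 M), 40 °C
Reagents that add atoms: none
Why: Ring-closing metathesis of an allyl 2-substituted acrylate closes the butenolide with loss of ethylene; the ring holds the acyl carbon and the CH2O group cis, which is the geometry needed later.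

Step 3
Reactants: 6 3-(2-{[tert-butyl(dimethyl)silyl]oxy}ethyl)furan-2(5H)-one; 7 allylmagnesium bromide
Product: 9 (2Z)-3-(2-{[tert-butyl(dimethyl)silyl]oxy}ethyl)-4-(prop-2-en-1-yl)hepta-2,6-diene-1,4-diol, via ring-opened allyl ketone alkoxide 8 (not isolated)
Conditions: allylMgBr (2.5 equiv), THF, −78 → 0 °C; aq. NH4Cl
Reagents that add atoms: allylmagnesium bromide (second equivalent, the same reagent as 7), C=CC[Mg]Br
Why: Two successive Grignard additions to the lactone carbonyl: the first equivalent opens the ring to the allyl ketone alkoxide 8 and the second adds to its carbonyl. Allyl reagents add 1,2 and faster than they deprotonate, and the Z geometry fixed by the butenolide ring is kept.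

Step 4
Reactants: 9 (2Z)-3-(2-{[tert-butyl(dimethyl)silyl]oxy}ethyl)-4-(prop-2-en-1-yl)hepta-2,6-diene-1,4-diol
Product: 10 (5Z)-5-(2-{[tert-butyl(dimethyl)silyl]oxy}ethyl)-7-[(4-methoxyphenyl)methoxy]-4-(prop-2-en-1-yl)hepta-1,5-dien-4-ol
Conditions: NaH (1.05 equiv), THF/DMF, 0 °C; PMBCl (1.05 equiv), Bu4NI (cat.), 0 °C → rt
Reagents that add atoms: 4-methoxybenzyl chloride (PMBCl), COc1ccc(CCl)cc1
Why: Williamson etherification; the primary allylic alkoxide is alkylated much faster than the hindered tertiary one, so one equivalent of base and halide should give the mono-ether.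

Step 5
Reactants: 10 (5Z)-5-(2-{[tert-butyl(dimethyl)silyl]oxy}ethyl)-7-[(4-methoxyphenyl)methoxy]-4-(prop-2-en-1-yl)hepta-1,5-dien-4-ol
Product: 11 1-[(2Z)-5-{[tert-butyl(dimethyl)silyl]oxy}-1-[(4-methoxyphenyl)methoxy]pent-2-en-3-yl]cyclopent-3-en-1-ol
Conditions: RuCl2(=CHPh)(PCy3)2 (first-generation Grubbs catalyst, 2 mol%), CH2Cl2, 40 °C
Reagents that add atoms: none
Why: Ring-closing metathesis of the diallyl carbinol (a 1,6-diene) gives the cyclopent-3-enol; the trisubstituted alkene does not engage this catalyst.

Step 6
Reactants: 11 1-[(2Z)-5-{[tert-butyl(dimethyl)silyl]oxy}-1-[(4-methoxyphenyl)methoxy]pent-2-en-3-yl]cyclopent-3-en-1-ol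
Product: 12 1-[(2R,3R)-2-(2-{[tert-butyl(dimethyl)silyl]oxy}ethyl)-3-{[(4-methoxyphenyl)methoxy]methyl}oxiran-2-yl]cyclopent-3-en-1-ol
Conditions: WO2(acac)2 (5 mol%), (1R,2R)-N,N'-dihydroxy-N,N'-bis(2,2-diphenylacetyl)cyclohexane-1,2-diamine (6 mol%), 30% aq. H2O2 (1.2 equiv), NaCl, CH2Cl2, rt
Reagents that add atoms: hydrogen peroxide, OO
Why: Tungsten–bishydroxamic acid asymmetric epoxidation of an allylic alcohol: the tertiary hydroxyl binds the metal and directs oxygen to the adjacent electron-rich trisubstituted alkene in preference to the homoallylic ring alkene. The ligand selects the enantioface so that C6 and C1' both become R, and their cis relationship follows from the Z alkene.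

Step 7
Reactants: 12 1-[(2R,3R)-2-(2-{[tert-butyl(dimethyl)silyl]oxy}ethyl)-3-{[(4-methoxyphenyl)methoxy]methyl}oxiran-2-yl]cyclopent-3-en-1-ol
Product: 13 (6R)-6-(2-{[tert-butyl(dimethyl)silyl]oxy}ethyl)-6-{(1S)-1-hydroxy-2-[(4-methoxyphenyl)methoxy]ethyl}cyclohex-3-en-1-one
Conditions: ZnBr2 (1.2 equiv), CH2Cl2, 0 °C → rt; pH 7 phosphate buffer
Reagents that add atoms: none
Why: ZnBr2 binds the epoxide oxygen (held also by the tertiary hydroxyl) and weakens the C6–O bond at the fully substituted carbon, while a ring CH2 on the carbinol carbon migrates to C6 anti to the departing oxygen as the carbinol oxygen becomes the C1 carbonyl. The closest known reaction type is the Lewis-acid semipinacol rearrangement of 2,3-epoxy tertiary alcohols to β-hydroxy ketones. The six-membered ring is not closed by a cyclisation; it arises by one-carbon enlargement of the cyclopentenol through a suprafacial 1,2-alkyl shift that forms C5–C6. Quaternary C6 is set by this stereospecific anti migration, so the epoxide configuration is transferred with inversion at C6. C1' keeps its C–O bond and its spatial arrangement, and its descriptor changes from R to S only because the substituent priorities change. The step needs cleavage of C6–O and not C1'–O, which the tertiary versus secondary substitution and the electron-withdrawing CH2OPMB group on C1' secure. It also needs carbon migration instead of hydride shift from C1' or bromide capture, which the electron push of the hydroxyl and the anti-periplanar ring bond secure. Either ring methylene of the carbinol carbon leads to the same product because the two are related by symmetry, and the low temperature and neutral quench are meant to keep C3=C4 out of conjugation.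

Step 8
Reactants: 13 (6R)-6-(2-{[tert-butyl(dimethyl)silyl]oxy}ethyl)-6-{(1S)-1-hydroxy-2-[(4-methoxyphenyl)methoxy]ethyl}cyclohex-3-en-1-one
Product: 15 (4S,6S)-6-(2-{[tert-butyl(dimethyl)silyl]oxy}ethyl)-4-hydroxy-6-{(1S)-1-hydroxy-2-[(4-methoxyphenyl)methoxy]ethyl}cyclohex-2-en-1-one, via syn-epoxy ketone 14 (not isolated)
Conditions: VO(acac)2 (5 mol%), tBuOOH (1.5 equiv), CH2Cl2, 0 °C → rt; aq. Na2S2O3 wash, crude 14 not purified; then Et3N, CH2Cl2, 0 °C → rt
Reagents that add atoms: tert-butyl hydroperoxide, CC(C)(C)OO
Why: Vanadium-catalysed hydroxyl-directed epoxidation: the vanadate ester of the C1' hydroxyl delivers oxygen to the face of C3=C4 that carries C1', and an epoxide on that face cannot be opened from the rear by the same hydroxyl. Et3N then opens the β,γ-epoxy ketone by E1cB (C2–H removed, C3–O broken), which leaves the C4–O bond intact, so C4 becomes S with its oxygen cis to C1'.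

Step 9
Reactants: 15 (4S,6S)-6-(2-{[tert-butyl(dimethyl)silyl]oxy}ethyl)-4-hydroxy-6-{(1S)-1-hydroxy-2-[(4-methoxyphenyl)methoxy]ethyl}cyclohex-2-en-1-one
Product: 16 (1S,5S)-5-(2-{[tert-butyl(dimethyl)silyl]oxy}ethyl)-5-{(1S)-1-hydroxy-2-[(4-methoxyphenyl)methoxy]ethyl}-4-oxocyclohex-2-en-1-yl acetate
Conditions: Ac2O (1.1 equiv), pyridine, CH2Cl2, −20 → 0 °C
Reagents that add atoms: acetic anhydride, CC(=O)OC(C)=O
Why: Acylation of the unhindered allylic C4 hydroxyl; the C1' hydroxyl is flanked by quaternary C6 and hydrogen-bonded to the ketone, so with one equivalent of anhydride and no nucleophilic catalyst it should stay free.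

Step 10
Reactants: 16 (1S,5S)-5-(2-{[tert-butyl(dimethyl)silyl]oxy}ethyl)-5-{(1S)-1-hydroxy-2-[(4-methoxyphenyl)methoxy]ethyl}-4-oxocyclohex-2-en-1-yl acetate
Product: 17 (1S,5S)-5-(2-hydroxyethyl)-5-{(1S)-1-hydroxy-2-[(4-methoxyphenyl)methoxy]ethyl}-4-oxocyclohex-2-en-1-yl acetate
Conditions: HF·pyridine, pyridine, THF, 0 °C → rt
Reagents that add atoms: none
Why: Fluoride cleavage of the primary silyl ether under buffered, non-basic conditions that spare the acetate, the PMB ether and the enone.

Step 11
Reactants: 17 (1S,5S)-5-(2-hydroxyethyl)-5-{(1S)-1-hydroxy-2-[(4-methoxyphenyl)methoxy]ethyl}-4-oxocyclohex-2-en-1-yl acetate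
Product: 19 (1S,5R,9S)-1-{[(4-methoxyphenyl)methoxy]methyl}-3,6-dioxo-2-oxaspiro[4.5]dec-7-en-9-yl acetate, via lactol 18 (not isolated)
Conditions: TEMPO (2,2,6,6-tetramethylpiperidin-1-oxyl, 20 mol%), PhI(OAc)2 (2.5 equiv), CH2Cl2, rt
Reagents that add atoms: none
Why: Oxoammonium oxidation is selective for the primary alcohol; at the aldehyde level C8 closes onto the C1' hydroxyl as lactol 18, which is oxidised on to the γ-lactone (oxidative lactonisation of a 1,4-diol).

Step 12
Reactants: 19 (1S,5R,9S)-1-{[(4-methoxyphenyl)methoxy]methyl}-3,6-dioxo-2-oxaspiro[4.5]dec-7-en-9-yl acetate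
Product: 20 (1S,5R,9S)-1-(hydroxymethyl)-3,6-dioxo-2-oxaspiro[4.5]dec-7-en-9-yl acetate
Conditions: DDQ (1.5 equiv), CH2Cl2/pH 7 buffer (10:1), 0 °C → rt
Reagents that add atoms: none
Why: Oxidative cleavage of the PMB ether through its benzylic oxocarbenium ion; the near-neutral medium leaves acetate, lactone and enone untouched.

Step 13
Reactants: 20 (1S,5R,9S)-1-(hydroxymethyl)-3,6-dioxo-2-oxaspiro[4.5]dec-7-en-9-yl acetate
Product: 22 (1R,5R,9S)-1-[(1E)-2-methyl-3-oxoprop-1-en-1-yl]-3,6-dioxo-2-oxaspiro[4.5]dec-7-en-9-yl acetate, via aldehyde 21 (not isolated)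
Conditions: Dess–Martin periodinane, NaHCO3, CH2Cl2, 0 °C → rt; then Ph3P=C(CH3)CHO, CH2Cl2/toluene, 40 °C
Reagents that add atoms: 2-(triphenylphosphoranylidene)propanal, CC(C=O)=P(c1ccccc1)(c1ccccc1)c1ccccc1
Why: Dess–Martin oxidation gives the α-acyloxy aldehyde, which is trapped in the same flask by the formyl-stabilised ylide (Wittig olefination); such ylides give the E-trisubstituted alkene and are too weakly basic to epimerise C1'.

Step 14
Reactants: 22 (1R,5R,9S)-1-[(1E)-2-methyl-3-oxoprop-1-en-1-yl]-3,6-dioxo-2-oxaspiro[4.5]dec-7-en-9-yl acetate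
Product: 23 (1R,5R,9S)-1-[(1E)-3-hydroxy-2-methylprop-1-en-1-yl]-3,6-dioxo-2-oxaspiro[4.5]dec-7-en-9-yl acetate
Conditions: NaBH4 (0.5 equiv), MeOH/CH2Cl2, −78 °C
Reagents that add atoms: none
Why: Chemoselective 1,2-reduction: at low temperature borohydride reduces the aldehyde much faster than the conjugated C1 ketone, which is also shielded by quaternary C6; lactone and acetate are inert.

Step 15
Reactants: 23 (1R,5R,9S)-1-[(1E)-3-hydroxy-2-methylprop-1-en-1-yl]-3,6-dioxo-2-oxaspiro[4.5]dec-7-en-9-yl acetate
Product: 24 (1R,5R,9S)-1-[(1E)-3-bromo-2-methylprop-1-en-1-yl]-3,6-dioxo-2-oxaspiro[4.5]dec-7-en-9-yl acetate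
Conditions: CBr4, PPh3, CH2Cl2, 0 °C
Reagents that add atoms: carbon tetrabromide, BrC(Br)(Br)Br
Why: Appel bromination of a primary allylic alcohol under neutral conditions; substitution at the primary carbon keeps the E geometry.

Step 16
Reactants: 25 2-methylbut-3-yn-2-ol
Product: 26 (3E)-2-methyl-4-(tributylstannyl)but-3-en-2-ol
Conditions: PdCl2(PPh3)2 (1 mol%), Bu3SnH, THF, 0 °C → rt
Reagents that add atoms: tributyltin hydride, CCCC[SnH](CCCC)CCCC
Why: Palladium-catalysed syn hydrostannation of a terminal alkyne; the bulky tertiary carbinol sends tin to the terminal carbon, giving the E-alkenylstannane.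

Step 17
Reactants: 24 (1R,5R,9S)-1-[(1E)-3-bromo-2-methylprop-1-en-1-yl]-3,6-dioxo-2-oxaspiro[4.5]dec-7-en-9-yl acetate; 26 (3E)-2-methyl-4-(tributylstannyl)but-3-en-2-ol
Product: 27 (1R,5R,9S)-1-[(1E,4E)-6-hydroxy-2,6-dimethylhepta-1,4-dien-1-yl]-3,6-dioxo-2-oxaspiro[4.5]dec-7-en-9-yl acetate (target)
Conditions: Pd2(dba)3 (2.5 mol%), AsPh3 (10 mol%), THF, rt
Reagents that add atoms: none
Why: Stille allyl–alkenyl coupling: zerovalent palladium adds to the primary allylic bromide much faster than it ionises the hindered allylic lactone or the secondary C4 acetate. The alkenyl group is transferred with retention and couples at the less hindered terminus, giving the skipped E,E-diene under neutral conditions that the acetate, the enone and the tertiary alcohol tolerate.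

## Compound list

1 | α-methylene-γ-butyrolactone (3-methylideneoxolan-2-one) | C=C1CCOC1=O | starting material
2 | allyl bromide (3-bromoprop-1-ene) | C=CCBr | starting material
3 | potassium 4-hydroxy-2-methylidenebutanoate | [K+].[O-]C(=O)C(=C)CCO | intermediate (not isolated)
4 | allyl 4-hydroxy-2-methylidenebutanoate | C=CCOC(=O)C(=C)CCO | intermediate (not isolated)
5 | prop-2-en-1-yl 4-{[tert-butyl(dimethyl)silyl]oxy}-2-methylidenebutanoate | C=CCOC(=O)C(=C)CCO[Si](C)(C)C(C)(C)C | intermediate
6 | 3-(2-{[tert-butyl(dimethyl)silyl]oxy}ethyl)furan-2(5H)-one | O=C1OCC=C1CCO[Si](C)(C)C(C)(C)C | intermediate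
7 | allylmagnesium bromide | C=CC[Mg]Br | starting material
8 | (2Z)-3-(2-{[tert-butyl(dimethyl)silyl]oxy}ethyl)-1-hydroxyhepta-2,6-dien-4-one, present as its bromomagnesium alkoxide | OC/C=C(CCO[Si](C)(C)C(C)(C)C)\C(=O)CC=C | intermediate (not isolated)
9 | (2Z)-3-(2-{[tert-butyl(dimethyl)silyl]oxy}ethyl)-4-(prop-2-en-1-yl)hepta-2,6-diene-1,4-diol | OC/C=C(CCO[Si](C)(C)C(C)(C)C)\C(O)(CC=C)CC=C | intermediate
10 | (5Z)-5-(2-{[tert-butyl(dimethyl)silyl]oxy}ethyl)-7-[(4-methoxyphenyl)methoxy]-4-(prop-2-en-1-yl)hepta-1,5-dien-4-ol | COc1ccc(COC/C=C(CCO[Si](C)(C)C(C)(C)C)\C(O)(CC=C)CC=C)cc1 | intermediate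
11 | 1-[(2Z)-5-{[tert-butyl(dimethyl)silyl]oxy}-1-[(4-methoxyphenyl)methoxy]pent-2-en-3-yl]cyclopent-3-en-1-ol | OC1(CC=CC1)/C(CCO[Si](C)(C)C(C)(C)C)=C\COCc1ccc(OC)cc1 | intermediate
12 | 1-[(2R,3R)-2-(2-{[tert-butyl(dimethyl)silyl]oxy}ethyl)-3-{[(4-methoxyphenyl)methoxy]methyl}oxiran-2-yl]cyclopent-3-en-1-ol (cis epoxide; key-step precursor) | OC1(CC=CC1)[C@]2(CCO[Si](C)(C)C(C)(C)C)O[C@@H]2COCc3ccc(OC)cc3 | intermediate
13 | (6R)-6-(2-{[tert-butyl(dimethyl)silyl]oxy}ethyl)-6-{(1S)-1-hydroxy-2-[(4-methoxyphenyl)methoxy]ethyl}cyclohex-3-en-1-one (key-step product) | O=C1CC=CC[C@@]1(CCO[Si](C)(C)C(C)(C)C)[C@H](O)COCc1ccc(OC)cc1 | intermediate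
14 | (1R,4S,6S)-4-(2-{[tert-butyl(dimethyl)silyl]oxy}ethyl)-4-{(1S)-1-hydroxy-2-[(4-methoxyphenyl)methoxy]ethyl}-7-oxabicyclo[4.1.0]heptan-3-one (epoxide oxygen syn to C1') | O=C1C[C@H]2O[C@H]2C[C@@]1(CCO[Si](C)(C)C(C)(C)C)[C@H](O)COCc1ccc(OC)cc1 | intermediate (not isolated)
15 | (4S,6S)-6-(2-{[tert-butyl(dimethyl)silyl]oxy}ethyl)-4-hydroxy-6-{(1S)-1-hydroxy-2-[(4-methoxyphenyl)methoxy]ethyl}cyclohex-2-en-1-one | O=C1C=C[C@@H](O)C[C@@]1(CCO[Si](C)(C)C(C)(C)C)[C@H](O)COCc1ccc(OC)cc1 | intermediate
16 | (1S,5S)-5-(2-{[tert-butyl(dimethyl)silyl]oxy}ethyl)-5-{(1S)-1-hydroxy-2-[(4-methoxyphenyl)methoxy]ethyl}-4-oxocyclohex-2-en-1-yl acetate | O=C1C=C[C@@H](OC(C)=O)C[C@@]1(CCO[Si](C)(C)C(C)(C)C)[C@H](O)COCc1ccc(OC)cc1 | intermediate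
17 | (1S,5S)-5-(2-hydroxyethyl)-5-{(1S)-1-hydroxy-2-[(4-methoxyphenyl)methoxy]ethyl}-4-oxocyclohex-2-en-1-yl acetate | O=C1C=C[C@@H](OC(C)=O)C[C@@]1(CCO)[C@H](O)COCc1ccc(OC)cc1 | intermediate
18 | (1S,5R,9S)-3-hydroxy-1-{[(4-methoxyphenyl)methoxy]methyl}-6-oxo-2-oxaspiro[4.5]dec-7-en-9-yl acetate (lactol, both C3 epimers) | CC(=O)O[C@@H]1C=CC(=O)[C@@]2(CC(O)O[C@@H]2COCc3ccc(OC)cc3)C1 | intermediate (not isolated)
19 | (1S,5R,9S)-1-{[(4-methoxyphenyl)methoxy]methyl}-3,6-dioxo-2-oxaspiro[4.5]dec-7-en-9-yl acetate | CC(=O)O[C@@H]1C=CC(=O)[C@@]2(CC(=O)O[C@@H]2COCc3ccc(OC)cc3)C1 | intermediate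
20 | (1S,5R,9S)-1-(hydroxymethyl)-3,6-dioxo-2-oxaspiro[4.5]dec-7-en-9-yl acetate | CC(=O)O[C@@H]1C=CC(=O)[C@@]2(CC(=O)O[C@@H]2CO)C1 | intermediate
21 | (1S,5R,9S)-1-formyl-3,6-dioxo-2-oxaspiro[4.5]dec-7-en-9-yl acetate | CC(=O)O[C@@H]1C=CC(=O)[C@@]2(CC(=O)O[C@@H]2C=O)C1 | intermediate (not isolated)
22 | (1R,5R,9S)-1-[(1E)-2-methyl-3-oxoprop-1-en-1-yl]-3,6-dioxo-2-oxaspiro[4.5]dec-7-en-9-yl acetate | CC(=O)O[C@@H]1C=CC(=O)[C@@]2(CC(=O)O[C@@H]2/C=C(\C)C=O)C1 | intermediate
23 | (1R,5R,9S)-1-[(1E)-3-hydroxy-2-methylprop-1-en-1-yl]-3,6-dioxo-2-oxaspiro[4.5]dec-7-en-9-yl acetate | CC(=O)O[C@@H]1C=CC(=O)[C@@]2(CC(=O)O[C@@H]2/C=C(\C)CO)C1 | intermediate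
24 | (1R,5R,9S)-1-[(1E)-3-bromo-2-methylprop-1-en-1-yl]-3,6-dioxo-2-oxaspiro[4.5]dec-7-en-9-yl acetate | CC(=O)O[C@@H]1C=CC(=O)[C@@]2(CC(=O)O[C@@H]2/C=C(\C)CBr)C1 | intermediate
25 | 2-methylbut-3-yn-2-ol | CC(C)(O)C#C | starting material
26 | (3E)-2-methyl-4-(tributylstannyl)but-3-en-2-ol | CC(C)(O)/C=C/[Sn](CCCC)(CCCC)CCCC | intermediate
27 | (+)-miliusane XVII, (1R,5R,9S)-1-[(1E,4E)-6-hydroxy-2,6-dimethylhepta-1,4-dien-1-yl]-3,6-dioxo-2-oxaspiro[4.5]dec-7-en-9-yl acetate | CC(=O)O[C@@H]1C=CC(=O)[C@@]2(CC(=O)O[C@@H]2/C=C(\C)C/C=C/C(C)(C)O)C1 | target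

## Step count and least certain steps

Total step count: 17. Longest linear sequence: 16 steps (steps 1–15 and 17); step 16 is a one-step branch.

**Step 7 (key step).** The tertiary cation may be captured by bromide, hydride may shift from C1' instead of carbon from C1, or C3=C4 may drift into conjugation with C1 under the Lewis acid. Fallback, from 12 back to 13: the tertiary hydroxyl is silylated (TMSCl, imidazole, CH2Cl2) to give the trimethylsilyl ether of 12, F1. This is treated with TMSOTf (10 mol%) in CH2Cl2 at −78 °C, the silyl-triflate-catalysed epoxy silyl ether variant of the semipinacol shift. In it the silyloxy group pushes harder, no bromide is present, and the silyl group passes to the new alkoxide, so the aldol is protected against retro-aldol cleavage as it forms. It should give the C1' trimethylsilyl ether of 13, F2, and citric acid in MeOH then returns 13.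

**Step 6.** The ring alkene, homoallylic to the same hydroxyl, may be epoxidised in competition, or enantioface selection may be poor at a hindered Z-configured tertiary allylic alcohol. Fallback, from 10 back to 12: before ring closure the only electron-rich alkene is the trisubstituted one. It is epoxidised without hydroxyl direction by Shi epoxidation (1,2:4,5-di-O-isopropylidene-β-D-erythro-2,3-hexodiulo-2,6-pyranose, the D-fructose-derived ketone, or its L-configured antipode as chosen by the spiro transition-state model, KHSO5, K2CO3, MeCN/dimethoxymethane, 0 °C) to give the epoxy diallyl carbinol F3. Ring-closing metathesis with RuCl2(=CHPh)(PCy3)2 then gives 12.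

**Step 8.** Oxygen delivery may lose facial control because the directing hydroxyl is two carbons from the alkene, or the alkene may move into conjugation before it is oxidised. Fallback, from 13 back to 16: epoxidation with 3-chloroperbenzoic acid (NaHCO3, CH2Cl2) and opening with Et3N would give both C4 epimers. The syn series continues as in the route. The anti-epoxy ketone F4 gives the C4 epimer of 15, F5, which is converged by a Mitsunobu reaction with acetic acid (PPh3, DIAD, THF, 0 °C). This inverts C4 and installs the acetate at the unhindered hydroxyl only, giving 16.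

**Step 9.** Site selectivity in the acylation may be lost (C1' hydroxyl also esterified), or the free β-hydroxy ketone may cleave by retro-aldol under base. Fallback, from 14 back to 19, with the lactone made before the enone is unveiled: 14 is isolated and desilylated with HF·pyridine buffered by excess pyridine (THF, 0 °C, mild enough to leave the epoxide closed) to the syn-epoxy keto diol F6. TEMPO/PhI(OAc)2 gives the syn-epoxy keto spirolactone F7. Et3N opens the epoxide to the 4-hydroxy enone spirolactone F8, whose only hydroxyl is acetylated (Ac2O, DMAP) to 19.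

**Step 17.** Slow tin-to-palladium transfer from the hindered, hydroxyl-bearing stannane would give the allylpalladium intermediate time to isomerise (loss of E geometry at C2'=C3', branched coupling) or let zerovalent palladium ionise the allylic lactone or the C4 acetate. Fallback, from 24 to 27: 24 is coupled with tributyl(vinyl)stannane, which transfers fast (Pd2(dba)3, AsPh3, THF, rt), to give the terminal 1,4-diene F9. Cross-metathesis of F9 with excess 2-methylbut-3-en-2-ol (RuCl2(=CH-2-iPrOC6H4)(H2IMes), second-generation Hoveyda–Grubbs catalyst, CH2Cl2, 40 °C) forms the E-configured C5'=C6' bond and the tertiary alcohol, giving 27.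

## Further compounds

F1 | step 7 | trimethylsilyl ether of 12 (tertiary O–SiMe3) | C[Si](C)(C)OC1(CC=CC1)[C@]2(CCO[Si](C)(C)C(C)(C)C)O[C@@H]2COCc3ccc(OC)cc3
F2 | step 7 | C1' trimethylsilyl ether of 13 | O=C1CC=CC[C@@]1(CCO[Si](C)(C)C(C)(C)C)[C@H](O[Si](C)(C)C)COCc1ccc(OC)cc1
F3 | step 6 | 4-[(2R,3R)-2-(2-{[tert-butyl(dimethyl)silyl]oxy}ethyl)-3-{[(4-methoxyphenyl)methoxy]methyl}oxiran-2-yl]hepta-1,6-dien-4-ol | C=CCC(O)(CC=C)[C@]1(CCO[Si](C)(C)C(C)(C)C)O[C@@H]1COCc2ccc(OC)cc2
F4 | step 8 | anti-epoxy ketone (C3–C4 epoxide oxygen trans to C1'; diastereomer of 14) | O=C1C[C@@H]2O[C@@H]2C[C@@]1(CCO[Si](C)(C)C(C)(C)C)[C@H](O)COCc1ccc(OC)cc1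
F5 | step 8 | C4 epimer of 15, (4R)-hydroxy enone | O=C1C=C[C@H](O)C[C@@]1(CCO[Si](C)(C)C(C)(C)C)[C@H](O)COCc1ccc(OC)cc1
F6 | step 9 | syn-epoxy keto diol (desilylated 14) | O=C1C[C@H]2O[C@H]2C[C@@]1(CCO)[C@H](O)COCc1ccc(OC)cc1
F7 | step 9 | syn-epoxy keto spirolactone | O=C1C[C@H]2O[C@H]2C[C@@]1(CC(=O)O3)[C@H]3COCc4ccc(OC)cc4
F8 | step 9 | 4-hydroxy enone spirolactone (deacetyl 19) | O[C@@H]1C=CC(=O)[C@@]2(CC(=O)O[C@@H]2COCc3ccc(OC)cc3)C1
F9 | step 17 | (1R,5R,9S)-1-[(1E)-2-methylpenta-1,4-dien-1-yl]-3,6-dioxo-2-oxaspiro[4.5]dec-7-en-9-yl acetate | CC(=O)O[C@@H]1C=CC(=O)[C@@]2(CC(=O)O[C@@H]2/C=C(\C)CC=C)C1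
A1 | alternative 1 | C4 tert-butyldimethylsilyl ether of the deacetyl target | CC(C)(C)[Si](C)(C)O[C@@H]1C=CC(=O)[C@@]2(CC(=O)O[C@@H]2/C=C(\C)C/C=C/C(C)(C)O)C1
A2 | alternative 1 | (1Z,3S,6R,7E,10E)-3-{[tert-butyl(dimethyl)silyl]oxy}-1-iodo-8,12-dimethyl-5-methylidenetrideca-1,7,10-triene-6,12-diol | I/C=C\[C@@H](O[Si](C)(C)C(C)(C)C)CC(=C)[C@H](O)/C=C(\C)C/C=C/C(C)(C)O
A3 | alternative 2 | spiro γ-lactone with C1 silyloxy, C4 dioxolane and PMB-oxymethyl on C1' | O=C1C[C@]2(CC3(OCCO3)CC[C@@H]2O[Si](C)(C)C(C)(C)C)[C@@H](COCc2ccc(OC)cc2)O1
A4 | alternative 2 | 1-(PMB-oxymethyl)spiro[3.5]nonan-2-one with C1 silyloxy and C4 dioxolane on the six-membered ring | O=C1C[C@]2(CC3(OCCO3)CC[C@@H]2O[Si](C)(C)C(C)(C)C)[C@H]1COCc4ccc(OC)cc4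
A5 | alternative 3 | all-cis cyclohexene with C1 silyloxy, C4 acetoxy, C6 formyl and CH2CO2Me | CC(=O)O[C@@H]1C=C[C@H](O[Si](C)(C)C(C)(C)C)[C@@](C=O)(CC(=O)OC)C1
A6 | alternative 3 | (1E,3E)-4-{[tert-butyl(dimethyl)silyl]oxy}buta-1,3-dien-1-yl acetate | CC(=O)O/C=C/C=C/O[Si](C)(C)C(C)(C)C
A7 | alternative 3 | methyl 3-formylbut-3-enoate | COC(=O)CC(=C)C=O
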